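The earlier runs and the new flask were computed with made-up constants; scatter was added.

Start from the zeta run and try the bench rule: after 5 half-lives a first-order loss is over. Its substrate falls from 52% of the charge at 3.00 min to 18% at 8.00 min, a half-life of 3.27 min, so the rule calls the run over at 16.4 min. Now test the rule with a ratio. At 15.0 min zeta shows 6% substrate but 14% target, so target is 14.9% of the vanished substrate, less than half of it. The rule therefore stops at the loss of substrate: in zeta the rest sits in an unseen pool, and target keeps rising.

| setting | zeta | beta | Sunday's | Saturday's |
|---|---|---|---|---|
| substrate | 0.30 M | 0.48 M | 0.20 M | 0.40 M |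
| remark | run made earlier | run made earlier |  |  |
| time |  |  | 40 min | 150 min |

| run | time / min | target / % | substrate / % |
|---|---|---|---|
| zeta | 3.00 | 6 | 52 |
| zeta | 5.00 | 5 | 36 |
| zeta | 8.00 | 11 | 18 |
| zeta | 12.0 | 10 | 13 |
| zeta | 15.0 | 14 | 6 |
| zeta | 25.0 | 20 | 5 |
| zeta | 40.0 | 30 | 5 |
| beta | 6.00 | 4 | 28 |
| beta | 12.0 | 7 | 13 |
| beta | 15.0 | 10 | 12 |
| beta | 25.0 | 16 | 8 |
| beta | 30.0 | 14 | 9 |
| beta | 40.0 | 22 | 8 |

(standard deviation of a reading: 2 percentage points)

* the flask that ends with the higher amount of target, in percent of the substrate charged, or "neither" when 2 percentage points or less lies between them (Sunday's / Saturday's / neither)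
* final target, as a percentage of the substrate charged, in Sunday's
* final target, as a percentage of the substrate charged, in Saturday's

So count on a slower clock. Call the drain time the time in which target's late pace would pass the whole charge. From 15.0 min to 40.0 min zeta gains 16 percentage points, a drain time of 156 min. Over the same span beta gains 12 points, giving 208 min. Beta's charge is 1.60 times zeta's and its drain time 1.33 times, so within the scatter let drain time grow with the charge and average the two runs. That gives 95.5 min for Sunday's and 191 min for Saturday's. Divide time by drain time: my count of target is 41.9% of the charge for Sunday's and 78.5% for Saturday's. Saturday's is closer to a full count, where the pool thins, so read my figure for it as high.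

The forecast names Saturday's as the flask with more target, with 40% for Sunday's and 68% for Saturday's, the latter lower than my count, since in its words the “rate seems to slacken with time”.

Sunday's ends at 37.2% and Saturday's at 64.2%, so Saturday's gives more.

    substrate → target, rate k1*[substrate]/(1 + ([substrate]/sat1)) (14.2 mM, k = 0.00428 /s)
    substrate ⇌ dormant form (K = 7.87, k = 0.00343 /s)
    target ⇌ isomer of the product (K = 0.460, k = 4.11 × 10⁻⁵ /s)
    substrate → decomposition product (k = 5.39 × 10⁻⁷ /s)

The unseen pool holds the dormant form, the resting state of the unconverted substrate, and Saturday's still has 23.2% of it at 150 min. Put the drain time to work again: Saturday's count of 78.5% stands against 64.2% found. The same flask left until 1.0 h counts 31.4% of its drain time and holds 35.4% target.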